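**The leftover.** In the noon run at 8.00 h, target reads 94.7% and solid substrate 0.6%, with a scatter of 0.5 percentage points. That leaves 5.3 points outside target, which I read as side product within that scatter, and this leftover is where I start. The dawn run, with more coupling partner, leaves 4.8 points outside target.

| setting | noon | dawn | flask |
|---|---|---|---|
| solid substrate | 0.020 M | 0.020 M | 0.020 M |
| coupling partner | 0.020 M (in portions, 3) | 0.031 M (in portions, 3) | 0.0140 M (in portions, 3) |
| remark | run made earlier; portions every 20 s | run made earlier; portions every 20 s | the portions of coupling partner follow each other after 20 s, the first at the start |
| time |  |  | 8.0 h |

| run | time / h | solid substrate / % | target / % |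
|---|---|---|---|
| noon | 0.667 | 0 | 89.6 |
| noon | 1.33 | 0.3 | 93.6 |
| noon | 2.50 | 0 | 93.3 |
| noon | 4.00 | 0 | 94.5 |
| noon | 8.00 | 0.6 | 94.7 |
| dawn | 1.50 | 0.1 | 94.5 |
| dawn | 3.00 | 0.1 | 94.5 |
| dawn | 5.00 | 0 | 95.3 |
| dawn | 6.00 | 0.5 | 95.5 |
| dawn | 8.00 | 0 | 95.2 |

(scatter of a reading: 0.5 percentage points)

- percentages count the solid substrate that a species holds: one side product counts as two
- solid, in amounts per volume of the solution: solid substrate
- at the start none of the solid substrate is in solution
- what has only dissolved of solid substrate counts as not reacted
- the reaction counts as stopped when no species that holds the solid substrate changes by six tenths of a point or more over the second half of the time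

- the state of affairs at 8.0 h: stopped, and by what, or still going (for what has run out or reacted, a solid counts together with what of it has only dissolved) (forward and back rates have come level / the coupling partner has run out first / all of the solid substrate has reacted / it is still moving)
- part of the solid substrate that has turned into other species by 8.0 h (what has only dissolved does not count)
- target at 8.0 h, in percent of the solid substrate charged
- side product at 8.0 h, in percent of the solid substrate charged

**Main step.** Suppose solid substrate and coupling partner give target one to one. The portions in this flask end within 40.0 s, far shorter than the noon run's first reading time, so I count them as one charge. The partner ceiling is [coupling partner] as charged, in percent of [solid substrate] as charged: 70.0%. This flask has less coupling partner than solid substrate, which makes it the limiting reagent, and my first answer for target is the ceiling.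

**Side product.** Side product counts two substrate units, and I assume it holds one coupling partner, so target plus half the side product equals the ceiling. From that leftover, the noon run reads side product per target of 5.60%. Round one gives side product 3.92% and target 68.0%. Putting that back gives side product 3.81% and target 68.1%.

**The remainder.** My conversion is 71.9%. I expect the rest to stay solid or dissolved, which counts as unreacted. Noon target reads 0.2 points higher at 8.00 h than at 4.00 h, against a scatter of 0.5 points, so I expect this flask to have stopped by 8.0 h.

**The forecast.** It says the coupling partner has run out first, with conversion 72%, target 67.5% and side product 4.3%, on “a roughly fixed branching ratio”. Its target stands below my 68.1%, and its side product above my 3.81%.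

**The result.** In this flask, the coupling partner has run out first; conversion is 72.7%, target 67.3% and side product 5.49%.

    dissolved substrate + coupling partner → target (k = 0.370 M⁻¹ s⁻¹)
    solid substrate + target → side product (k = 0.0140 M⁻¹ s⁻¹)
    solid substrate ⇌ dissolved substrate, rate k3*(cs3 - [dissolved substrate]) while solid is left; crystals form when [dissolved substrate] > cs3 (solubility = 8.40 mM, k = 0.00440 s⁻¹)

Target forms from dissolved substrate and coupling partner while solid substrate turns target into side product, and conversion reaches 95% of its final value by 0.430 h. At 4.00 h, coupling partner stands at 0%, and 27.3% remains as dissolved substrate. Target plus half the side product comes to 70.0%, matching the ceiling, though side product exceeds my 3.81%.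

**Second flask.** With 0.0035 M of coupling partner, the neighbour's ceiling is 17.5%. It gives target 1.71% and side product 31.6%, so target plus half the side product is 17.5%.

The readings were computed from invented constants; the scatter is artificial.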